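The diester is cut at both C6–O bonds into a (2E,6E)-diacid and two copies of one amino alcohol, and the cis-fused cyclopenta[c]pyridine of the latter is opened at C1–C7a. The feature exploited is that ring-fusion carbon C7a lies two bonds from oxygenated C6 in the cyclopentane ring and carries the nitrogen-bound methylene C1 of the piperidine ring. As part of a C6 ketone conjugated through C7, C7a becomes an electrophilic β-carbon, while C1 can be a nitrogen-stabilised nucleophilic radical. Photoredox decarboxylation of an N-methylglycine arm delivers this radical, closing the piperidine and setting C7a and C7 at once. The precursor is an (R)-2-methylcyclopent-2-enone bearing at C4 an (R)-1-[carboxymethyl(methyl)amino]propan-2-yl chain.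

Key step: step 10

Remarks on the chemistry
- **Numbering and configuration.** Cyclopenta[c]pyridine numbering (C1, N2, C3, C4, C4a, C5, C6, C7, C7a) is used for all atoms that end up in the bicycle. Each unit of the target is (4R,4aS,6R,7S,7aR). H-4, H-4a and H-7a share one face, and the C7 methyl and the C6 oxygen lie on the convex face.
- **Ring-size correction.** Michael addition of an aldehyde to ethyl vinyl ketone followed by aldol condensation passes through a 1,5-keto aldehyde. It therefore closes a 4-substituted 2-methylcyclohex-2-enone, not the five-membered enone needed here. The cyclopentenone is instead made from a hepta-1,6-dien-3-one by metathesis. This also avoids an epimerisable α-branched aldehyde at C4a.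
- **Relative configuration at C4/C4a.** The C4 methyl must be trans to the C7a carbon within any ring that contains C3, C4, C4a and C5. Anti conjugate addition to a 5-methyl unsaturated δ-lactone gives exactly this relationship.
- **Assumption.** Sarcosine tert-butyl ester is used as the free base, liberated from its commercial hydrochloride by a carbonate wash.

Step 1
Reactants: 1 methyl (S)-3-hydroxy-2-methylpropanoate
Product: 2 methyl (S)-3-[(tert-butyldimethylsilyl)oxy]-2-methylpropanoate
Conditions: TBSCl, imidazole, CH2Cl2, 0 °C to rt
Reagents that add atoms: tert-butyldimethylsilyl chloride, CC(C)(C)[Si](C)(C)Cl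
Why: Imidazole-promoted silyl ether formation on a primary alcohol is routine and too mild to disturb the stereocentre next to the ester, which later becomes C4.

Step 2
Reactants: 2 methyl (S)-3-[(tert-butyldimethylsilyl)oxy]-2-methylpropanoate
Product: 3 (S)-3-[(tert-butyldimethylsilyl)oxy]-2-methylpropanal
Conditions: i-Bu2AlH (1.1 equiv), CH2Cl2, −78 °C; aq. potassium sodium tartrate
Reagents that add atoms: none
Why: Partial ester reduction with i-Bu2AlH stops at the aluminium hemiacetal at −78 °C and releases the aldehyde only on work-up, and the α-stereocentre holds when the aldehyde is carried on without storage.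

Step 3
Reactants: 3 (S)-3-[(tert-butyldimethylsilyl)oxy]-2-methylpropanal
Product: 4 methyl (R,Z)-5-[(tert-butyldimethylsilyl)oxy]-4-methylpent-2-enoate
Conditions: (CF3CH2O)2P(O)CH2CO2Me, KN(SiMe3)2, 18-crown-6, THF, −78 °C
Reagents that add atoms: methyl bis(2,2,2-trifluoroethyl)phosphonoacetate, COC(=O)CP(=O)(OCC(F)(F)F)OCC(F)(F)F
Why: Still–Gennari modification of the Horner–Wadsworth–Emmons olefination, in which the trifluoroethyl phosphonate and the crown-ether-separated potassium ion make elimination fast and kinetically Z-selective, at a temperature where the aldehyde does not epimerise.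

Step 4
Reactants: 4 methyl (R,Z)-5-[(tert-butyldimethylsilyl)oxy]-4-methylpent-2-enoate
Product: 6 (R)-5-methyl-5,6-dihydro-2H-pyran-2-one, via hydroxy enoate 5 (not isolated)
Conditions: 2 M aq. HCl (cat.), THF, rt
Reagents that add atoms: none
Why: Acid-catalysed desilylation frees the primary alcohol, which the Z-alkene holds next to the ester so that transesterification to the six-membered unsaturated lactone follows spontaneously without touching the stereocentre.

Step 5
Reactants: 6 (R)-5-methyl-5,6-dihydro-2H-pyran-2-one
Product: 8 (4R,5R)-5-methyl-4-vinyltetrahydro-2H-pyran-2-one, via silyl ketene acetal 7 (not isolated)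
Conditions: CH2=CHMgBr (1.5 equiv), CuBr·SMe2 (10 mol %), TMSCl (2 equiv), THF, −78 °C; then 1 M HCl, 0 °C
Reagents that add atoms: vinylmagnesium bromide, C=C[Mg]Br; chlorotrimethylsilane, C[Si](C)(C)Cl (silicon retained only in 7)
Why: Copper-catalysed, chlorosilane-accelerated conjugate addition of a Grignard reagent, in which the vinyl group enters the β-carbon anti to the neighbouring methyl group (axial attack on the half-chair with pseudoaxial methyl), so that the future C4a is set trans to the C4 methyl within the lactone ring.

Step 6
Reactants: 8 (4R,5R)-5-methyl-4-vinyltetrahydro-2H-pyran-2-one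
Product: 10 (R)-5-[(R)-1-hydroxypropan-2-yl]-2-methylhepta-1,6-dien-3-one, via hydroxy Weinreb amide 9 (not isolated)
Conditions: MeNH(OMe)·HCl (2 equiv), i-PrMgCl (4 equiv), THF, −20 °C; then CH2=C(CH3)MgBr (3 equiv), −20 to 0 °C; aq. NH4Cl
Reagents that add atoms: isopropenylmagnesium bromide, CC(=C)[Mg]Br; N,O-dimethylhydroxylamine hydrochloride, CNOC.Cl (retained only in 9)
Why: One-pot Weinreb ketone synthesis, in which the magnesium amide opens the lactone to amide 9, whose chelated tetrahedral adduct with the alkenyl Grignard reagent persists until work-up, so a single addition occurs and no stereocentre is involved.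

Step 7
Reactants: 10 (R)-5-[(R)-1-hydroxypropan-2-yl]-2-methylhepta-1,6-dien-3-one
Product: 11 (R)-4-[(R)-1-hydroxypropan-2-yl]-2-methylcyclopent-2-en-1-one
Conditions: second-generation Hoveyda–Grubbs catalyst (H2IMes)Cl2Ru(=CH-2-i-PrOC6H4) (5 mol %), CH2Cl2 (0.01 M), 40 °C
Reagents that add atoms: none
Why: Ring-closing metathesis of a 1,6-dien-3-one, initiated at the monosubstituted vinyl group and closed onto the 1,1-disubstituted enone alkene with loss of ethene, gives the five-membered enone under neutral conditions that cannot epimerise the allylic C4a centre.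

Step 8
Reactants: 11 (R)-4-[(R)-1-hydroxypropan-2-yl]-2-methylcyclopent-2-en-1-one; 12 sarcosine tert-butyl ester
Product: 14 tert-butyl N-methyl-N-{(R)-2-[(R)-3-methyl-4-oxocyclopent-2-en-1-yl]propyl}glycinate, via primary triflate 13 (not isolated)
Conditions: Tf2O (1.1 equiv), 2,6-di-tert-butyl-4-methylpyridine (1.3 equiv), CH2Cl2, −78 °C; then 12 (1.5 equiv), i-Pr2NEt (2 equiv), −78 to 0 °C
Reagents that add atoms: trifluoromethanesulfonic anhydride, O=S(=O)(OS(=O)(=O)C(F)(F)F)C(F)(F)F (retained only in 13)
Why: SN2 N-alkylation of a secondary amine by a primary alkyl triflate generated in situ takes place at the CH2 carbon well below 0 °C, so the adjacent stereocentre is untouched and the hindered α-methyl enone is spared from aza-Michael addition.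

Step 9
Reactants: 14 tert-butyl N-methyl-N-{(R)-2-[(R)-3-methyl-4-oxocyclopent-2-en-1-yl]propyl}glycinate
Product: 15 N-methyl-N-{(R)-2-[(R)-3-methyl-4-oxocyclopent-2-en-1-yl]propyl}glycine (zwitterion)
Conditions: TFA/CH2Cl2 (1:2), 0 °C to rt; evaporation, then Amberlyst A-21, MeOH
Reagents that add atoms: none
Why: Acidolysis of a tert-butyl ester (loss of the tert-butyl cation as isobutene) is compatible with the enone and with the protonated amine and needs no base that could deconjugate the enone.

Step 10
Reactants: 15 N-methyl-N-{(R)-2-[(R)-3-methyl-4-oxocyclopent-2-en-1-yl]propyl}glycine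
Product: 17 (4R,4aS,7S,7aR)-2,4,7-trimethyloctahydro-6H-cyclopenta[c]pyridin-6-one, via aminomethyl radical 16 (not isolated)
Conditions: Ir[dF(CF3)ppy]2(dtbbpy)PF6 (1 mol %), Cs2CO3 (0.6 equiv), DMF (0.01 M), Ar, 450 nm LEDs, 25 °C; then DBU (0.3 equiv), 25 °C
Reagents that add atoms: none
Why: The excited trivalent iridium complex takes one electron from the amino carboxylate of 15, CO2 is lost, and the nucleophilic radical 16 arises only at C1 because deprotonation at the other α-C–H sites cannot compete with decarboxylation. The closest known reaction type is the photoredox decarboxylative Giese addition of α-amino acids to enones, run here within one molecule. Radical 16 attacks the electrophilic β-carbon C7a in a 6-exo-trig closure that forms C1–C7a and the piperidine ring, the 7-endo alternative at the methyl-bearing α-carbon C7 being mismatched in polarity and more hindered. C7a is controlled by the existing C4a centre, since the short tether (C4, C3, N2) can reach the enone only from the face to which it is attached, so H-4a and H-7a end up cis. The α-keto radical is reduced by the divalent iridium complex to the C6–C7 enolate, which closes the catalytic cycle, and protonation followed by DBU equilibration next to the ketone places the C7 methyl on the convex face, trans to C1. High dilution suppresses intermolecular addition, and C4 and C4a carry no acidic or oxidisable position that the conditions address.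

Step 11
Reactants: 17 (4R,4aS,7S,7aR)-2,4,7-trimethyloctahydro-6H-cyclopenta[c]pyridin-6-one
Product: 18 (4R,4aS,6S,7S,7aR)-2,4,7-trimethyloctahydro-1H-cyclopenta[c]pyridin-6-ol (6-epi alcohol, hydroxyl on the concave face, trans to the C7 methyl)
Conditions: NaBH4, MeOH, −20 to 0 °C
Reagents that add atoms: none
Why: Borohydride reduction of a cyclopentanone, in which the small hydride should reach C6 from the convex face because C1 and C4 of the piperidine ring cover the concave face, a direction that also matches the preference of small hydrides for the trans alcohol in 2-methylcyclopentanones, so C6 is set as S.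

Step 12
Reactants: 19 geranyl acetate
Product: 20 (2E,6E)-8-hydroxy-3,7-dimethylocta-2,6-dien-1-yl acetate
Conditions: SeO2 (10 mol %), t-BuOOH (2.5 equiv), salicylic acid (10 mol %), CH2Cl2, 0 °C to rt
Reagents that add atoms: tert-butyl hydroperoxide, CC(C)(C)OO (terminal oxygen source); selenium dioxide, O=[Se]=O (catalytic oxygen carrier)
Why: Riley-type allylic oxidation (ene reaction followed by [2,3]-sigmatropic shift) run catalytically in SeO2 attacks the E-methyl group of the electron-richer terminal alkene, the alkene next to the acetate being deactivated, and so fixes the 6E geometry.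

Step 13
Reactants: 20 (2E,6E)-8-hydroxy-3,7-dimethylocta-2,6-dien-1-yl acetate
Product: 21 (2E,6E)-2,6-dimethylocta-2,6-diene-1,8-diol
Conditions: K2CO3 (cat.), MeOH, rt
Reagents that add atoms: none
Why: Carbonate-catalysed transesterification with methanol removes the acetate without affecting either alkene.

Step 14
Reactants: 21 (2E,6E)-2,6-dimethylocta-2,6-diene-1,8-diol
Product: 22 (2E,6E)-2,6-dimethylocta-2,6-dienedial
Conditions: activated MnO2 (excess), CH2Cl2, rt
Reagents that add atoms: none
Why: Heterogeneous MnO2 oxidation is selective for allylic alcohols, both hydroxyl groups qualify, and the neutral medium keeps both E-alkenes from isomerising.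

Step 15
Reactants: 22 (2E,6E)-2,6-dimethylocta-2,6-dienedial
Product: 23 (2E,6E)-2,6-dimethylocta-2,6-dienedioic acid
Conditions: NaClO2, NaH2PO4, 2-methylbut-2-ene, t-BuOH/H2O, 0 °C to rt
Reagents that add atoms: sodium chlorite, [Na+].[O-]Cl=O
Why: Pinnick oxidation converts enals into enoic acids under buffered conditions without E/Z scrambling, the alkene scavenger removing hypochlorous acid.

Step 16
Reactants: 18 (4R,4aS,6S,7S,7aR)-2,4,7-trimethyloctahydro-1H-cyclopenta[c]pyridin-6-ol (2.2 equiv); 23 (2E,6E)-2,6-dimethylocta-2,6-dienedioic acid
Product: 24 bis[(4R,4aS,6R,7S,7aR)-2,4,7-trimethyloctahydro-1H-cyclopenta[c]pyridin-6-yl] (2E,6E)-2,6-dimethylocta-2,6-dienedioate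
Conditions: PPh3 (3 equiv), DIAD (3 equiv), THF, 0 °C to rt
Reagents that add atoms: none
Why: Double Mitsunobu esterification, in which each secondary alcohol is activated as an oxyphosphonium ion and displaced by a carboxylate of 23 in an SN2 process from the open convex face, which inverts C6 from S to R at both ends while the tertiary amines and the E-alkenes are spectators.

Compound list
1 | methyl (S)-3-hydroxy-2-methylpropanoate | COC(=O)[C@@H](C)CO | starting material
2 | methyl (S)-3-[(tert-butyldimethylsilyl)oxy]-2-methylpropanoate | COC(=O)[C@@H](C)CO[Si](C)(C)C(C)(C)C | intermediate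
3 | (S)-3-[(tert-butyldimethylsilyl)oxy]-2-methylpropanal | O=C[C@@H](C)CO[Si](C)(C)C(C)(C)C | intermediate
4 | methyl (R,Z)-5-[(tert-butyldimethylsilyl)oxy]-4-methylpent-2-enoate | COC(=O)/C=C\[C@@H](C)CO[Si](C)(C)C(C)(C)C | intermediate
5 | methyl (R,Z)-5-hydroxy-4-methylpent-2-enoate (not isolated) | COC(=O)/C=C\[C@@H](C)CO | intermediate
6 | (R)-5-methyl-5,6-dihydro-2H-pyran-2-one | O=C1C=C[C@@H](C)CO1 | intermediate
7 | (3R,4R)-3-methyl-6-(trimethylsilyloxy)-4-vinyl-3,4-dihydro-2H-pyran, the silyl ketene acetal of 8 (not isolated) | C[Si](C)(C)OC1=C[C@H](C=C)[C@@H](C)CO1 | intermediate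
8 | (4R,5R)-5-methyl-4-vinyltetrahydro-2H-pyran-2-one (methyl and vinyl trans) | O=C1C[C@H](C=C)[C@@H](C)CO1 | intermediate
9 | (3R,4R)-5-hydroxy-N-methoxy-N,4-dimethyl-3-vinylpentanamide, formed as its chloromagnesium alkoxide (not isolated) | CON(C)C(=O)C[C@H](C=C)[C@@H](C)CO | intermediate
10 | (R)-5-[(R)-1-hydroxypropan-2-yl]-2-methylhepta-1,6-dien-3-one | C=C(C)C(=O)C[C@H](C=C)[C@@H](C)CO | intermediate
11 | (R)-4-[(R)-1-hydroxypropan-2-yl]-2-methylcyclopent-2-en-1-one | O=C1C[C@@H]([C@@H](C)CO)C=C1C | intermediate
12 | sarcosine tert-butyl ester | CNCC(=O)OC(C)(C)C | starting material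
13 | (R)-2-[(R)-3-methyl-4-oxocyclopent-2-en-1-yl]propyl trifluoromethanesulfonate (not isolated) | O=C1C[C@@H]([C@@H](C)COS(=O)(=O)C(F)(F)F)C=C1C | intermediate
14 | tert-butyl N-methyl-N-{(R)-2-[(R)-3-methyl-4-oxocyclopent-2-en-1-yl]propyl}glycinate | O=C1C[C@@H]([C@@H](C)CN(C)CC(=O)OC(C)(C)C)C=C1C | intermediate
15 | N-methyl-N-{(R)-2-[(R)-3-methyl-4-oxocyclopent-2-en-1-yl]propyl}glycine (key-step precursor) | O=C1C[C@@H]([C@@H](C)CN(C)CC(=O)O)C=C1C | intermediate
16 | C1 aminomethyl radical derived from 15 by loss of CO2 (not isolated) | O=C1C[C@@H]([C@@H](C)CN(C)[CH2])C=C1C | intermediate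
17 | (4R,4aS,7S,7aR)-2,4,7-trimethyloctahydro-6H-cyclopenta[c]pyridin-6-one (cis-fused, key-step product) | O=C1C[C@@H]2[C@@H](CN(C)C[C@@H]2C)[C@@H]1C | intermediate
18 | (4R,4aS,6S,7S,7aR)-2,4,7-trimethyloctahydro-1H-cyclopenta[c]pyridin-6-ol | O[C@H]1C[C@@H]2[C@@H](CN(C)C[C@@H]2C)[C@@H]1C | intermediate
19 | geranyl acetate | CC(C)=CCC/C(C)=C/COC(C)=O | starting material
20 | (2E,6E)-8-hydroxy-3,7-dimethylocta-2,6-dien-1-yl acetate | OC/C(C)=C/CC/C(C)=C/COC(C)=O | intermediate
21 | (2E,6E)-2,6-dimethylocta-2,6-diene-1,8-diol | OC/C(C)=C/CC/C(C)=C/CO | intermediate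
22 | (2E,6E)-2,6-dimethylocta-2,6-dienedial | O=C/C(C)=C/CC/C(C)=C/C=O | intermediate
23 | (2E,6E)-2,6-dimethylocta-2,6-dienedioic acid | OC(=O)/C(C)=C/CC/C(C)=C/C(=O)O | intermediate
24 | bis[(4R,4aS,6R,7S,7aR)-2,4,7-trimethyloctahydro-1H-cyclopenta[c]pyridin-6-yl] (2E,6E)-2,6-dimethylocta-2,6-dienedioate (CNP0240822.3) | C/C(=C\C(=O)O[C@@H]1C[C@@H]2[C@@H](CN(C)C[C@@H]2C)[C@@H]1C)CC/C=C(\C)C(=O)O[C@@H]1C[C@@H]2[C@@H](CN(C)C[C@@H]2C)[C@@H]1C | target

Total step count: 16. Longest linear sequence: 12 (steps 1 to 11, then step 16). The diacid branch (steps 12 to 15) runs in parallel.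

Steps most likely to fail

1. **Step 10.**
   - What may go wrong: the α-amino radical may be quenched by hydrogen-atom transfer, or oxidised on to an iminium ion, faster than it cyclises. Continued single-electron oxidation may also wear down the tertiary amine product.
   - Fallback: it sets out from 11, which is converted to triflate 13 as in step 8. The triflate is used to alkylate N-methyl-1-(trimethylsilyl)methanamine instead of 12, giving the α-silylamine enone F1. F1 is irradiated with 9,10-dicyanoanthracene as electron-transfer sensitiser in MeCN/MeOH (above 400 nm), which should give the aminium radical cation. Methanol-assisted loss of the silyl group then leads to the same radical 16 without any carboxylate or base in the medium, and the route is rejoined at 17.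

2. **Step 11.**
   - What may go wrong: facial selectivity in hydride delivery may erode, because the C7 methyl group shields part of the convex face and competes with the shielding of the concave face by the piperidine ring.
   - Fallback: it sets out from 17, which is reduced without any demand on selectivity, and the epimers are separated. The 6R alcohol F2 already has the configuration of the target. It is esterified with 23 with retention by carbodiimide coupling (EDC·HCl, DMAP, CH2Cl2), while any 18 still goes through step 16. Both streams arrive at 24.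

3. **Step 16.**
   - What may go wrong: the activated alcohol may eliminate towards C5, or the reaction may stall at the mono-ester stage, because the incoming carboxylate has to pass the neighbouring C7 methyl group.
   - Fallback: it sets out from 18, which is converted with MsCl and Et3N in CH2Cl2 at 0 °C into the mesylate F3. Separately, 23 is turned with Cs2CO3 in DMF into the dicaesium dicarboxylate F4. Heating F3 (2.2 equiv) with F4 in DMF at about 50 °C should give the double SN2 displacement with inversion at C6. Intramolecular attack by N2 is excluded because nitrogen sits on the same face as the leaving group. The route is rejoined at 24.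

Further compounds
F1 | step 10 | (R)-2-methyl-4-[(R)-1-{methyl[(trimethylsilyl)methyl]amino}propan-2-yl]cyclopent-2-en-1-one | O=C1C[C@@H]([C@@H](C)CN(C)C[Si](C)(C)C)C=C1C
F2 | step 11 | (4R,4aS,6R,7S,7aR)-2,4,7-trimethyloctahydro-1H-cyclopenta[c]pyridin-6-ol | O[C@@H]1C[C@@H]2[C@@H](CN(C)C[C@@H]2C)[C@@H]1C
F3 | step 16 | (4R,4aS,6S,7S,7aR)-2,4,7-trimethyloctahydro-1H-cyclopenta[c]pyridin-6-yl methanesulfonate | CS(=O)(=O)O[C@H]1C[C@@H]2[C@@H](CN(C)C[C@@H]2C)[C@@H]1C
F4 | step 16 | dicaesium (2E,6E)-2,6-dimethylocta-2,6-dienedioate | [Cs+].[Cs+].[O-]C(=O)/C(C)=C/CC/C(C)=C/C(=O)[O-]
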